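## Retrosynthetic overview

1. The target's ten-membered ring carries a C1 ketone that is flanked by quaternary C10 and sits 1,5 to the C5–C6 edge of the γ-lactone, with the C4 methyl stereocentre in between. This is a cyclodec-5-en-1-one pattern.
2. Key disconnection: the ten-membered carbocycle (C1–C10) comes from the six-membered carbinol 16 (ring C1–C10–C9–C8–C7–C6) by an anionic oxy-Cope ring expansion. It breaks C1–C6, forms C3–C4, sets C4, and unveils the C1 ketone and the E C5=C6 olefin.
3. After the rearrangement: C2=C3 dehydrogenation and peripheral epoxidation give the oxirane; C12 is added by alkyne hydroxycarbonylation; iodolactonisation onto C5=C6 closes the α-methylene lactone.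
4. Before it: an asymmetric Diels–Alder reaction of dienyl acetate 4 with enynal 8 builds the cyclohexene and sets C6, C7 and C8; OH-directed epoxidation and Ti-mediated opening set C9 and C10.
5. Ring order: cyclohexene (Diels–Alder) → ten-membered carbocycle (oxy-Cope) → oxirane → γ-lactone.

Key step: step 11

Remark on notation: all ring compounds carry the germacrane atom labels of the target. C1 is the ketone, C2/C3 the oxirane, C4 bears methyl C15, C6 bears the lactone oxygen, C8 the crotonate, C9 the acetate, C10 the OH and methyl C14, and C11/C12/C13 form the methylene lactone. The six-membered intermediates keep these labels. β is the face of the C7–C11 bond in the target; α is the opposite face. TBS = tert-butyldimethylsilyl, PMB = 4-methoxybenzyl.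

Assumption: the facial sense of the oxazaborolidinium catalyst in step 4 is taken from the formyl C–H···O binding model. The (S)-catalyst is written; its mirror image is used if the first run shows the opposite sense.

## Route

Step 1
Reactants: 1 (tert-butyldimethylsilyloxy)acetaldehyde; 2 2-(triphenyl-λ5-phosphanylidene)propanal
Product: 3 (E)-4-(TBS-oxy)-2-methylbut-2-enal
Conditions: toluene, 80 °C
Reagents that add atoms: none
Why: Wittig olefination with a stabilised formyl ylide reacts only at the more electrophilic aliphatic aldehyde and should give the E-trisubstituted enal.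

Step 2
Reactants: 3 (E)-4-(TBS-oxy)-2-methylbut-2-enal
Product: 4 (1E,3E)-4-(TBS-oxy)-2-methylbuta-1,3-dien-1-yl acetate
Conditions: Ac2O, Et3N, DMAP (cat.), 60 °C
Reagents that add atoms: acetic anhydride CC(=O)OC(C)=O
Why: γ-Deprotonation of the enal gives the extended dienolate, which is O-acetylated (dienol acetate formation); the (1E,3E) isomer, the only one that can reach the s-cis form needed in step 4, should predominate under these equilibrating conditions.

Step 3
Reactants: 5 but-2-yn-1-ol; 6 (triphenyl-λ5-phosphanylidene)acetaldehyde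
Product: 8 (E)-hex-2-en-4-ynal, via but-2-ynal 7 (not isolated)
Conditions: activated MnO2, CH2Cl2, reflux
Reagents that add atoms: none
Why: Tandem MnO2 oxidation/Wittig olefination traps the volatile ynal as it forms, and the stabilised ylide should give the E-enal.

Step 4
Reactants: 4 (1E,3E)-4-(TBS-oxy)-2-methylbuta-1,3-dien-1-yl acetate; 8 (E)-hex-2-en-4-ynal
Product: 9 cyclohexene aldehyde: 1β-acetoxy-8β-(TBS-oxy)-7β-formyl-10-methyl-6α-(prop-1-ynyl)cyclohex-9-ene
Conditions: oxazaborolidinium triflimide from (S)-α,α-diphenylprolinol, o-tolylboroxine and Tf2NH (20 mol %), CH2Cl2, −78 to −40 °C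
Reagents that add atoms: none
Why: In this Lewis-acid-catalysed normal-demand Diels–Alder reaction the silyloxy terminus (C8) bonds to the formyl-bearing carbon (ortho rule), the endo formyl group ends cis to both diene oxygens and trans to the propynyl group, and the chiral cation shields one enal face, so C1, C8, C7 and C6 are set together.

Step 5
Reactants: 9 cyclohexene aldehyde
Product: 10 1β-acetoxy-8β-(TBS-oxy)-7β-formyl-10-methyl-6α-[(Z)-prop-1-enyl]cyclohex-9-ene
Conditions: H2 (1 atm), Lindlar catalyst, quinoline, EtOAc, rt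
Reagents that add atoms: none
Why: Lindlar semihydrogenation adds H2 syn to the internal alkyne and should give the Z-propenyl group; the aldehyde and the trisubstituted ring olefin do not react.

Step 6
Reactants: 10 Z-propenyl aldehyde
Product: 12 7β-ethynyl-10-methyl-6α-[(Z)-prop-1-enyl]-8β-(TBS-oxy)cyclohex-9-en-1β-ol, via alkynyl acetate 11 (not isolated)
Conditions: dimethyl (1-diazo-2-oxopropyl)phosphonate, K2CO3, MeOH, 0 °C to rt
Reagents that add atoms: dimethyl (1-diazo-2-oxopropyl)phosphonate CC(=O)C(=[N+]=[N-])P(=O)(OC)OC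
Why: Seyferth–Gilbert homologation with the Bestmann–Ohira reagent turns the formyl group into the C11≡C13 alkyne, and the same K2CO3/MeOH cleaves the allylic acetate; the 7β,6α-trans arrangement is the more stable one, so C7 should not epimerise.

Step 7
Reactants: 12 allylic alcohol
Product: 13 9β,10β-epoxide of 12 (1β-OH, 10α-methyl)
Conditions: VO(acac)2 (5 mol %), t-BuOOH, CH2Cl2, 0 °C
Reagents that add atoms: tert-butyl hydroperoxide CC(C)(C)OO
Why: Hydroxyl-directed vanadium-catalysed epoxidation delivers oxygen syn to the C1 hydroxyl (β face) and should select the allylic trisubstituted olefin over the homoallylic Z-propenyl group and the alkyne.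

Step 8
Reactants: 13 epoxy alcohol
Product: 14 7β-ethynyl-10α-methyl-9α-(PMB-oxy)-6α-[(Z)-prop-1-enyl]-8β-(TBS-oxy)cyclohexane-1β,10β-diol
Conditions: Ti(OiPr)4 (1.5 equiv), 4-methoxybenzyl alcohol (5 equiv), CH2Cl2, rt to 40 °C
Reagents that add atoms: 4-methoxybenzyl alcohol COc1ccc(CO)cc1
Why: Titanium-mediated opening of a 2,3-epoxy alcohol occurs at C-3 (here C9) with inversion, which is also the trans-diaxial (Fürst–Plattner) mode for the chair with C6 and C7 substituents equatorial; this gives the 9α-ether and keeps the epoxide oxygen as the 10β-hydroxyl.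

Step 9
Reactants: 14 diol
Product: 15 7β-ethynyl-10β-hydroxy-10α-methyl-9α-(PMB-oxy)-6α-[(Z)-prop-1-enyl]-8β-(TBS-oxy)cyclohexan-1-one
Conditions: Dess–Martin periodinane, pyridine, CH2Cl2, 0 °C
Reagents that add atoms: none
Why: Dess–Martin oxidation converts the only secondary alcohol into the ketone under near-neutral conditions, so the tertiary C10 hydroxyl survives and the β,γ-unsaturated ketone should neither conjugate nor epimerise at C6.

Step 10
Reactants: 15 ketol
Product: 16 1β-ethenyl-7β-ethynyl-10α-methyl-9α-(PMB-oxy)-6α-[(Z)-prop-1-enyl]-8β-(TBS-oxy)cyclohexane-1α,10β-diol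
Conditions: CH2=CHMgBr (3.5 equiv), anhydrous CeCl3, THF, −78 °C; aq NH4Cl
Reagents that add atoms: vinylmagnesium bromide C=C[Mg]Br
Why: Cerium-mediated Grignard 1,2-addition should occur by equatorial attack on the β face, because the axial path is blocked by the syn-axial C9 ether and the α face carries the C6 propenyl and C10 methyl groups; this places the vinyl group trans to the propenyl group.

Step 11
Reactants: 16 dialkenyl carbinol
Product: 18 (5E)-7β-ethynyl-10β-hydroxy-4β,10α-dimethyl-9α-(PMB-oxy)-8β-(TBS-oxy)cyclodec-5-en-1-one, via tripotassium enolate 17 (not isolated)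
Conditions: KH (3.5 equiv), 18-crown-6, THF, 0 °C to rt; then aq NH4Cl, −78 °C
Reagents that add atoms: none
Why: Deprotonation gives the C1 alkoxide (with the C10 alkoxide and the acetylide as spectators), which undergoes the charge-accelerated [3,3]-sigmatropic shift of the C3=C2–C1–C6–C5=C4 unit: the C1–C6 bond of the six-membered ring breaks as C3–C4 forms. The closest known reaction type is the anionic oxy-Cope ring expansion of trans-1,2-dialkenylcyclohexanols to (E)-cyclodec-5-en-1-ones. The ten-membered ring arises by this four-atom ring expansion through a chair-like six-membered transition state, not by an end-to-end closure. C4 is set by chirality transfer from C6: with the C6–C7 ring bond equatorial and the methyl of the Z-propenyl group axial in the chair, C3 bonds to the face of C4 that gives the 4α-H, 15β-methyl centre, and the equatorial C6–C7 bond becomes the E C5=C6 olefin. The step needs chair over boat and [3,3] over alkoxide-induced C1–C6 heterolysis; the vinyl and propenyl groups are trans and diequatorial in the only chair that avoids syn-diaxial carbon substituents, which holds the two olefin termini within bonding distance. The enolate forms only toward C2 because C10 is quaternary, and cold protonation returns the C1 ketone.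

Step 12
Reactants: 18 cyclodecenone
Product: 19 (5E)-7β-ethynyl-8β,10β-dihydroxy-4β,10α-dimethyl-9α-(PMB-oxy)cyclodec-5-en-1-one
Conditions: HF·pyridine, pyridine, THF, 0 °C to rt
Reagents that add atoms: none
Why: Fluoride-mediated desilylation frees the C8 hydroxyl while the PMB ether, the ketone and the olefin are inert to buffered HF.

Step 13
Reactants: 19 8β-alcohol
Product: 20 8β-[(E)-but-2-enoyloxy] ester of 19 (9α-OPMB, 10β-OH)
Conditions: (E)-crotonic anhydride, pyridine, DMAP (cat.), CH2Cl2, 0 °C
Reagents that add atoms: (E)-crotonic anhydride C/C=C/C(=O)OC(=O)/C=C/C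
Why: DMAP-catalysed acylation esterifies the secondary C8 hydroxyl, and the tertiary C10 hydroxyl should not react under these mild conditions.

Step 14
Reactants: 20 crotonate PMB ether
Product: 21 (5E)-8β-[(E)-but-2-enoyloxy]-7β-ethynyl-9α,10β-dihydroxy-4β,10α-dimethylcyclodec-5-en-1-one
Conditions: DDQ, CH2Cl2/pH 7 buffer (10:1), 0 °C to rt
Reagents that add atoms: none
Why: Oxidative cleavage of the PMB ether by DDQ in wet solvent proceeds through the benzylic oxocarbenium ion and leaves the ester, the alkyne and the olefins untouched.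

Step 15
Reactants: 21 9α-alcohol
Product: 22 (5E)-9α-acetoxy-8β-[(E)-but-2-enoyloxy]-7β-ethynyl-10β-hydroxy-4β,10α-dimethylcyclodec-5-en-1-one
Conditions: Ac2O, pyridine, DMAP (cat.), CH2Cl2, 0 °C
Reagents that add atoms: acetic anhydride CC(=O)OC(C)=O
Why: Acetylation of the secondary C9 hydroxyl is fast at 0 °C, so migration of the neighbouring crotonate should not compete, and the tertiary C10 hydroxyl stays free.

Step 16
Reactants: 22 alkyne
Product: 23 2-[(5E)-9α-acetoxy-8β-[(E)-but-2-enoyloxy]-10β-hydroxy-4β,10α-dimethyl-1-oxocyclodec-5-en-7β-yl]prop-2-enoic acid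
Conditions: Pd(OAc)2 (2 mol %), 2-(diphenylphosphino)pyridine, MsOH (cat.), CO (20 bar), H2O, acetone, 45 °C
Reagents that add atoms: carbon monoxide [C-]#[O+]; water O
Why: Palladium-catalysed Markovnikov hydroxycarbonylation of a terminal alkyne gives the 2-substituted acrylic acid (C12 from CO), and alkynes react far faster than olefins with this catalyst.

Step 17
Reactants: 23 acrylic acid
Product: 24 (2Z,5E)-dienone acid: 23 with a Z C2=C3 double bond
Conditions: IBX (2.5 equiv), DMSO/fluorobenzene, 65–70 °C
Reagents that add atoms: none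
Why: IBX dehydrogenation can only proceed through the C2 enol because C10 is quaternary, and it should give the Z-enone, the geometry a ten-membered ring accommodates with less strain.

Step 18
Reactants: 24 Z-enone acid
Product: 25 2α,3α-epoxy ketone acid (cis-oxirane; other centres as in 24)
Conditions: t-BuOOH, DBU (2.2 equiv), CH2Cl2, 0 °C
Reagents that add atoms: tert-butyl hydroperoxide CC(C)(C)OO
Why: In this Weitz–Scheffer epoxidation the peroxide anion should attack C3 from the peripheral face (anti to C5, with H-4 held in the enone plane by allylic strain) and close before C2–C3 rotation, giving the cis 2α,3α-oxirane; the acrylate carboxylate and the crotonate are poor acceptors.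

Step 19
Reactants: 25 epoxy ketone acid
Product: 26 5α-iodo-6α,12-olide: 5α-iodo derivative of the target
Conditions: I2, NaHCO3, MeCN/H2O, 0 °C, dark
Reagents that add atoms: iodine II
Why: In this 5-exo iodolactonisation iodine should add to the E C5=C6 olefin from its peripheral face (anti to C8), and the carboxylate, held on the ring side, closes anti at C6, which gives the 6α-O, 7β-C trans-fused α-methylene-γ-butyrolactone.

Step 20
Reactants: 26 iodolactone
Product: 27 target CNP0358125.1
Conditions: Bu3SnH (1.1 equiv), Et3B/air, toluene, −78 to 0 °C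
Reagents that add atoms: none
Why: Radical deiodination should be selective because iodine abstraction by the stannyl radical at low temperature is much faster than its addition to the acrylate or the carbonyl groups, and the C5 radical has no favourable cyclisation path.

## Compound list

1 | (tert-butyldimethylsilyloxy)acetaldehyde | O=CCO[Si](C)(C)C(C)(C)C | starting material
2 | 2-(triphenyl-λ5-phosphanylidene)propanal | CC(C=O)=P(c1ccccc1)(c1ccccc1)c1ccccc1 | starting material
3 | (E)-4-(TBS-oxy)-2-methylbut-2-enal | O=C/C(C)=C/CO[Si](C)(C)C(C)(C)C | intermediate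
4 | (1E,3E)-4-(TBS-oxy)-2-methylbuta-1,3-dien-1-yl acetate | CC(=O)O/C=C(C)/C=C/O[Si](C)(C)C(C)(C)C | intermediate
5 | but-2-yn-1-ol | CC#CCO | starting material
6 | (triphenyl-λ5-phosphanylidene)acetaldehyde | O=CC=P(c1ccccc1)(c1ccccc1)c1ccccc1 | starting material
7 | but-2-ynal (not isolated) | CC#CC=O | intermediate
8 | (E)-hex-2-en-4-ynal | CC#C/C=C/C=O | intermediate
9 | 1β-acetoxy-8β-(TBS-oxy)-7β-formyl-10-methyl-6α-(prop-1-ynyl)cyclohex-9-ene | CC(=O)O[C@H]1C(C)=C[C@@H](O[Si](C)(C)C(C)(C)C)[C@@H](C=O)[C@@H]1C#CC | intermediate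
10 | 1β-acetoxy-8β-(TBS-oxy)-7β-formyl-10-methyl-6α-[(Z)-prop-1-enyl]cyclohex-9-ene | CC(=O)O[C@H]1C(C)=C[C@@H](O[Si](C)(C)C(C)(C)C)[C@@H](C=O)[C@@H]1/C=C\C | intermediate
11 | 1β-acetoxy-7β-ethynyl analogue of 10 (alkynyl acetate, not isolated) | CC(=O)O[C@H]1C(C)=C[C@@H](O[Si](C)(C)C(C)(C)C)[C@@H](C#C)[C@@H]1/C=C\C | intermediate
12 | 7β-ethynyl-10-methyl-6α-[(Z)-prop-1-enyl]-8β-(TBS-oxy)cyclohex-9-en-1β-ol | O[C@H]1C(C)=C[C@@H](O[Si](C)(C)C(C)(C)C)[C@@H](C#C)[C@@H]1/C=C\C | intermediate
13 | 9β,10β-epoxide of 12 | O[C@H]1[C@@]2(C)O[C@H]2[C@@H](O[Si](C)(C)C(C)(C)C)[C@@H](C#C)[C@@H]1/C=C\C | intermediate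
14 | 9α-(PMB-oxy)-1β,10β-diol (10α-methyl, 8β-OTBS, 7β-ethynyl, 6α-(Z)-propenyl) | O[C@H]1[C@@](C)(O)[C@H](OCc2ccc(OC)cc2)[C@@H](O[Si](C)(C)C(C)(C)C)[C@@H](C#C)[C@@H]1/C=C\C | intermediate
15 | cyclohexan-1-one with 10β-OH, 10α-methyl, 9α-OPMB, 8β-OTBS, 7β-ethynyl, 6α-(Z)-propenyl | O=C1[C@@](C)(O)[C@H](OCc2ccc(OC)cc2)[C@@H](O[Si](C)(C)C(C)(C)C)[C@@H](C#C)[C@@H]1/C=C\C | intermediate
16 | 1β-ethenyl-1α,10β-diol (other substituents as in 15) | C=C[C@@]1(O)[C@@](C)(O)[C@H](OCc2ccc(OC)cc2)[C@@H](O[Si](C)(C)C(C)(C)C)[C@@H](C#C)[C@@H]1/C=C\C | intermediate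
17 | tripotassium C1(2)-enolate/C10-alkoxide/acetylide of 18 (not isolated) | [K+].[K+].[K+].[C-]#C[C@H]1/C=C/[C@@H](C)C/C=C(\[O-])[C@@](C)([O-])[C@H](OCc2ccc(OC)cc2)[C@H]1O[Si](C)(C)C(C)(C)C | intermediate
18 | (5E)-7β-ethynyl-10β-hydroxy-4β,10α-dimethyl-9α-(PMB-oxy)-8β-(TBS-oxy)cyclodec-5-en-1-one | C#C[C@H]1/C=C/[C@@H](C)CCC(=O)[C@@](C)(O)[C@H](OCc2ccc(OC)cc2)[C@H]1O[Si](C)(C)C(C)(C)C | intermediate
19 | 8β-alcohol from 18 | C#C[C@H]1/C=C/[C@@H](C)CCC(=O)[C@@](C)(O)[C@H](OCc2ccc(OC)cc2)[C@H]1O | intermediate
20 | 8β-(E)-crotonate of 19 | C#C[C@H]1/C=C/[C@@H](C)CCC(=O)[C@@](C)(O)[C@H](OCc2ccc(OC)cc2)[C@H]1OC(=O)/C=C/C | intermediate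
21 | 9α,10β-diol 8β-crotonate | C#C[C@H]1/C=C/[C@@H](C)CCC(=O)[C@@](C)(O)[C@H](O)[C@H]1OC(=O)/C=C/C | intermediate
22 | 9α-acetate 8β-crotonate alkyne | C#C[C@H]1/C=C/[C@@H](C)CCC(=O)[C@@](C)(O)[C@H](OC(C)=O)[C@H]1OC(=O)/C=C/C | intermediate
23 | 2-substituted acrylic acid from 22 | C=C(C(=O)O)[C@H]1/C=C/[C@@H](C)CCC(=O)[C@@](C)(O)[C@H](OC(C)=O)[C@H]1OC(=O)/C=C/C | intermediate
24 | (2Z,5E)-dienone acid | C=C(C(=O)O)[C@H]1/C=C/[C@@H](C)/C=C\C(=O)[C@@](C)(O)[C@H](OC(C)=O)[C@H]1OC(=O)/C=C/C | intermediate
25 | 2α,3α-epoxy ketone acid | C=C(C(=O)O)[C@H]1/C=C/[C@@H](C)[C@@H]2O[C@@H]2C(=O)[C@@](C)(O)[C@H](OC(C)=O)[C@H]1OC(=O)/C=C/C | intermediate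
26 | 5α-iodo-6α,12-olide | C=C1C(=O)O[C@@H]2[C@H](I)[C@@H](C)[C@@H]3O[C@@H]3C(=O)[C@@](C)(O)[C@H](OC(C)=O)[C@@H](OC(=O)/C=C/C)[C@@H]12 | intermediate
27 | CNP0358125.1 (9α-acetoxy-8β-crotonyloxy-2α,3α-epoxy-10β-hydroxy-1-oxogermacr-11(13)-en-6α,12-olide) | C=C1C(=O)O[C@@H]2C[C@@H](C)[C@@H]3O[C@@H]3C(=O)[C@@](C)(O)[C@H](OC(C)=O)[C@@H](OC(=O)/C=C/C)[C@@H]12 | target

## Step count and risks

Total step count: 20. Longest linear sequence: 19 (steps 1, 2 and 4–20; step 3 is a one-step side branch).

Most likely to fail, first: step 11. The polyanion may not rearrange cleanly. The axial methyl of the Z-propenyl group slows the chair [3,3] shift, so alkoxide-induced heterolysis of C1–C6 (net 1,3-shift or fragmentation), a boat pathway that erodes the C4 configuration, or decomposition of the aggregated trianion can compete. The fallback removes the charges and uses a neutral siloxy-Cope rearrangement. It sets out from 16: silylation of both tertiary hydroxyls with 1-(trimethylsilyl)imidazole should give the bis(trimethylsilyl) ether F1. Heating F1 in toluene (sealed vessel, 200–220 °C) should give the ring-expanded trimethylsilyl enol ether F2 through the same chair. Brief treatment with K2CO3 in MeOH at 0 °C removes both trimethylsilyl groups and returns to the route at 18.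

Second: step 4. Regio-, endo- or enantiofacial control may be incomplete. Hetero-Diels–Alder or Mukaiyama-type attack at the activated formyl group may compete. The strong Lewis acid may cleave the silyl dienol ether. The fallback replaces catalyst control by a covalent chiral controller on the diene. It sets out from 3: the potassium dienolate (KHMDS, THF, −78 °C) is acylated with (R)-O-methylmandeloyl chloride (or its mirror image, as the π-stacking model requires) to give the dienyl O-methylmandelate F3. Cycloaddition with 8 under mild conditions (toluene, 60 °C, or BF3·OEt2 at −78 °C) should give the mandelate adduct F4 as a separable diastereomer. Lindlar semihydrogenation gives the Z-propenyl mandelate F5. The Bestmann–Ohira/K2CO3/MeOH treatment of step 6 then homologates the aldehyde and cleaves the auxiliary ester, returning to the route at 12.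

Third: step 8. The alcohol is a weak nucleophile, so the opening may be slow, isopropoxide may be transferred from titanium instead, or attack may leak to the tertiary C10. The fallback uses the benchmark carboxylic acid nucleophile and then exchanges the protecting group. It sets out from 13: Ti(OiPr)4 and benzoic acid should give the 9α-benzoate 1β,10β-diol F6. 2,2-Dimethoxypropane/PPTS protects the cis-diol as the 1,10-acetonide benzoate F7. K2CO3/MeOH removes the benzoate to give the 9α-alcohol acetonide F8. PMB trichloroacetimidate with La(OTf)3 (cat.) gives the PMB ether acetonide F9. Aqueous acetic acid removes the acetonide and returns to the route at 14.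

## Further compounds

F1 | step 11 | bis(trimethylsilyl) ether of 16 (1α-OTMS, 10β-OTMS) | C=C[C@@]1(O[Si](C)(C)C)[C@@](C)(O[Si](C)(C)C)[C@H](OCc2ccc(OC)cc2)[C@@H](O[Si](C)(C)C(C)(C)C)[C@@H](C#C)[C@@H]1/C=C\C
F2 | step 11 | trimethylsilyl enol ether (C1=C2) of 18 with 10β-OTMS | C#C[C@H]1/C=C/[C@@H](C)C/C=C(\O[Si](C)(C)C)[C@@](C)(O[Si](C)(C)C)[C@H](OCc2ccc(OC)cc2)[C@H]1O[Si](C)(C)C(C)(C)C
F3 | step 4 | (1E,3E)-4-(TBS-oxy)-2-methylbuta-1,3-dien-1-yl (R)-2-methoxy-2-phenylacetate | CO[C@H](c1ccccc1)C(=O)O/C=C(C)/C=C/O[Si](C)(C)C(C)(C)C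
F4 | step 4 | 1β-[(R)-O-methylmandeloyloxy] analogue of 9 | CO[C@H](c1ccccc1)C(=O)O[C@H]1C(C)=C[C@@H](O[Si](C)(C)C(C)(C)C)[C@@H](C=O)[C@@H]1C#CC
F5 | step 4 | 1β-[(R)-O-methylmandeloyloxy] analogue of 10 | CO[C@H](c1ccccc1)C(=O)O[C@H]1C(C)=C[C@@H](O[Si](C)(C)C(C)(C)C)[C@@H](C=O)[C@@H]1/C=C\C
F6 | step 8 | 9α-benzoyloxy-1β,10β-diol (other substituents as in 14) | O[C@H]1[C@@](C)(O)[C@H](OC(=O)c2ccccc2)[C@@H](O[Si](C)(C)C(C)(C)C)[C@@H](C#C)[C@@H]1/C=C\C
F7 | step 8 | 1β,10β-O-isopropylidene acetal of F6 | CC1(C)O[C@H]2[C@@](C)(O1)[C@H](OC(=O)c3ccccc3)[C@@H](O[Si](C)(C)C(C)(C)C)[C@@H](C#C)[C@@H]2/C=C\C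
F8 | step 8 | 9α-alcohol 1β,10β-acetonide | CC1(C)O[C@H]2[C@@](C)(O1)[C@H](O)[C@@H](O[Si](C)(C)C(C)(C)C)[C@@H](C#C)[C@@H]2/C=C\C
F9 | step 8 | 9α-PMB ether 1β,10β-acetonide | CC1(C)O[C@H]2[C@@](C)(O1)[C@H](OCc3ccc(OC)cc3)[C@@H](O[Si](C)(C)C(C)(C)C)[C@@H](C#C)[C@@H]2/C=C\C
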